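**Retrosynthetic overview**
- The target is traced back, through hydrogenolysis, O-methylation and C3 hydroxylation (lithiation, borate, oxidation), to a 7-O-benzyl-5-hydroxy-6,8-dimethoxy-4'-methoxyflavone.
- Key disconnection: the pyranone ring (ring C) is cut at C4a–C4, C4–C3 and O1–C2 into a 2-iodoresorcinol, carbon monoxide and 4-ethynylanisole. Ring C is the only ring formed; ring A comes from syringol and ring B from the alkyne.
- Feature used: C4a lies between C5 and C8a, which both carry oxygen, and the ring A pattern C5(OH)–C6(OMe)–C7(O)–C8(OMe)–C8a(O) is mirror-symmetric about the C7···C4a axis. A symmetric 2-iodoresorcinol can therefore give either hydroxyl to O1 and keep the other as the C5 hydroxyl.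
- The iodoresorcinol comes from O-benzylsyringol by dibromination ortho to the two methoxy groups, exchange of both bromines for hydroxyl, and iodination of the last free ring carbon.

Key step: step 5

Remark: syringol, benzyl bromide, carbon monoxide and 4-ethynylanisole are taken as purchased. The transient enaminone 11 is drawn as its E isomer; either geometry would close to the same flavone.

**Route**

Step 1
Reactants: 1 2,6-dimethoxyphenol (syringol); 2 benzyl bromide
Product: 3 2-(benzyloxy)-1,3-dimethoxybenzene
Conditions: K2CO3, DMF, 60 °C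
Reagents that add atoms: none
Why: Williamson ether synthesis; the benzyl ether masks the future C7 oxygen and removes the para-directing free phenol, so that the two methoxy groups direct the next step.

Step 2
Reactants: 3 2-(benzyloxy)-1,3-dimethoxybenzene
Product: 4 3-(benzyloxy)-1,5-dibromo-2,4-dimethoxybenzene
Conditions: N-bromosuccinimide (2.1 equiv), MeCN, 0 °C to rt, dark
Reagents that add atoms: N-bromosuccinimide, O=C1CCC(=O)N1Br
Why: Electrophilic aromatic bromination; each in-plane methoxy group directs ortho to itself and para to the other, as 1,2,3-trialkoxybenzenes brominate at C4 and then C6, while the twisted central benzyloxy group leaves C5 unactivated.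

Step 3
Reactants: 4 3-(benzyloxy)-1,5-dibromo-2,4-dimethoxybenzene
Product: 6 5-(benzyloxy)-4,6-dimethoxybenzene-1,3-diol, via bis(pinacol boronate) 5 (not isolated)
Conditions: B2pin2 (2.5 equiv), Pd2(dba)3 (2 mol %), XPhos (8 mol %), KOAc, 1,4-dioxane, 100 °C; then THF, NaOH aq., H2O2 (30 % aq.), 0 °C; NH4Cl aq. work-up under argon
Reagents that add atoms: hydrogen peroxide, OO (both new oxygens of 6); bis(pinacolato)diboron, CC1(C)OB(B2OC(C)(C)C(C)(C)O2)OC1(C)C (boryl groups of intermediate 5 only, lost on oxidation)
Why: Double Miyaura borylation followed by oxidation of the C–B bonds with basic hydrogen peroxide (1,2-aryl shift from boron to oxygen) exchanges each bromine for hydroxyl without organolithium reagents that would endanger the benzyl ether.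

Step 4
Reactants: 6 5-(benzyloxy)-4,6-dimethoxybenzene-1,3-diol
Product: 7 5-(benzyloxy)-2-iodo-4,6-dimethoxybenzene-1,3-diol
Conditions: I2 (1.05 equiv), NaHCO3, THF–H2O, 0 °C, argon
Reagents that add atoms: iodine, II
Why: Electrophilic iodination of a phenol; the only unsubstituted ring carbon lies ortho to both hydroxyls and para to the benzyloxy group, and the mild I2/NaHCO3 system used to make 2-iodoresorcinol from resorcinol should not oxidise the electron-rich ring.

Step 5
Reactants: 7 5-(benzyloxy)-2-iodo-4,6-dimethoxybenzene-1,3-diol; 8 carbon monoxide; 9 4-ethynylanisole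
Product: 12 7-(benzyloxy)-5-hydroxy-6,8-dimethoxy-2-(4-methoxyphenyl)-4H-chromen-4-one, via ynone 10 (not isolated), via enaminone 11 (not isolated)
Conditions: PdCl2(dppf) (5 mol %), 9 (1.3 equiv), Et2NH (excess), DMF, CO (20 bar), 100 °C, no copper
Reagents that add atoms: diethylamine, CCNCC (held only in intermediate 11 and released again on ring closure; no reagent atom remains in 12)
Why: Zerovalent palladium, formed from the divalent precatalyst, adds oxidatively into the C–I bond of 7, CO inserts to give the aroylpalladium species, and coupling with the amine-activated alkyne 9 gives ynone 10, which forms C4a–C4 and C4–C3. Et2NH then adds to the alkyne carbon that becomes C2 to give enaminone 11, and a phenol oxygen attacks that same carbon and expels the amine, which forms O1–C2. The closest known reaction is the palladium-catalysed carbonylative Sonogashira annulation of 2-iodophenols with terminal alkynes in a secondary amine, which gives flavones directly. The pyranone ring closes in the 6-endo mode (formally 6-endo-dig on the ynone, in practice addition–elimination on the enaminone), and no stereocenter is formed. The step needs 6-endo closure to the flavone and not 5-exo closure to the aurone, which the enaminone secures because it leaves C2 as the only electrophilic carbon for oxygen; it also needs carbonylative over direct coupling, which CO pressure, the absence of copper and the wide-bite-angle dppf ligand on the hindered electron-rich iodide should favour. No choice between the two hydroxyls arises, since the mirror symmetry of 7 makes them equivalent: one becomes O1 and the other the chelated C5 hydroxyl.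

Step 6
Reactants: 12 7-(benzyloxy)-5-hydroxy-6,8-dimethoxy-2-(4-methoxyphenyl)-4H-chromen-4-one; 2 benzyl bromide
Product: 13 5,7-bis(benzyloxy)-6,8-dimethoxy-2-(4-methoxyphenyl)-4H-chromen-4-one
Conditions: K2CO3, n-Bu4NI (cat.), DMF, 70 °C
Reagents that add atoms: none
Why: Williamson benzylation of the hydrogen-bonded C5 hydroxyl, which needs warm DMF and iodide catalysis, removes the only acidic proton before the lithiation.

Step 7
Reactants: 13 5,7-bis(benzyloxy)-6,8-dimethoxy-2-(4-methoxyphenyl)-4H-chromen-4-one
Product: 16 5,7-bis(benzyloxy)-3-hydroxy-6,8-dimethoxy-2-(4-methoxyphenyl)-4H-chromen-4-one, via 3-lithioflavone 14 (not isolated), via lithium trimethoxyborate 15 (not isolated)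
Conditions: lithium diisopropylamide (1.5 equiv), THF, −78 °C; B(OMe)3 (3 equiv), −78 °C to 0 °C; AcOH, H2O2 (30 % aq.), 0 °C to rt
Reagents that add atoms: hydrogen peroxide, OO (the C3 oxygen of 16); for the intermediates only: lithium diisopropylamide, [Li+].CC(C)[N-]C(C)C (lithium of 14 and 15), and trimethyl borate, COB(OC)OC (borate of 15)
Why: Carbonyl-directed lithiation of a 5-O-protected flavone at C3, borylation and oxidation of the C–B bond are a known way to flavonols; at −78 °C the amide base should leave the benzyl ethers untouched.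

Step 8
Reactants: 16 5,7-bis(benzyloxy)-3-hydroxy-6,8-dimethoxy-2-(4-methoxyphenyl)-4H-chromen-4-one
Product: 17 5,7-bis(benzyloxy)-3,6,8-trimethoxy-2-(4-methoxyphenyl)-4H-chromen-4-one
Conditions: MeI, K2CO3, acetone, reflux
Reagents that add atoms: iodomethane, CI
Why: O-Methylation (SN2) of the only free hydroxyl, the flavonol C3–OH.

Step 9
Reactants: 17 5,7-bis(benzyloxy)-3,6,8-trimethoxy-2-(4-methoxyphenyl)-4H-chromen-4-one
Product: 18 5,7-dihydroxy-3,6,8-trimethoxy-2-(4-methoxyphenyl)-4H-chromen-4-one
Conditions: H2 (1 atm), Pd/C (10 wt %), EtOAc–MeOH, rt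
Reagents that add atoms: none
Why: Hydrogenolysis of both aryl benzyl ethers releases the C5 and C7 hydroxyls; the tetrasubstituted C2=C3 bond of the 3-methoxyflavone and the methyl ethers should not be reduced at one atmosphere.

**Compound list**
1 | 2,6-dimethoxyphenol (syringol) | COc1cccc(OC)c1O | starting material
2 | benzyl bromide | BrCc1ccccc1 | starting material
3 | 2-(benzyloxy)-1,3-dimethoxybenzene | COc1cccc(OC)c1OCc1ccccc1 | intermediate
4 | 3-(benzyloxy)-1,5-dibromo-2,4-dimethoxybenzene | COc1c(Br)cc(Br)c(OC)c1OCc1ccccc1 | intermediate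
5 | 2,2'-[5-(benzyloxy)-4,6-dimethoxy-1,3-phenylene]bis(4,4,5,5-tetramethyl-1,3,2-dioxaborolane) | COc1c(B2OC(C)(C)C(C)(C)O2)cc(B2OC(C)(C)C(C)(C)O2)c(OC)c1OCc1ccccc1 | intermediate
6 | 5-(benzyloxy)-4,6-dimethoxybenzene-1,3-diol | COc1c(O)cc(O)c(OC)c1OCc1ccccc1 | intermediate
7 | 5-(benzyloxy)-2-iodo-4,6-dimethoxybenzene-1,3-diol | COc1c(O)c(I)c(O)c(OC)c1OCc1ccccc1 | intermediate
8 | carbon monoxide | [C-]#[O+] | starting material
9 | 4-ethynylanisole | C#Cc1ccc(OC)cc1 | starting material
10 | 1-[4-(benzyloxy)-2,6-dihydroxy-3,5-dimethoxyphenyl]-3-(4-methoxyphenyl)prop-2-yn-1-one | COc1ccc(C#CC(=O)c2c(O)c(OC)c(OCc3ccccc3)c(OC)c2O)cc1 | intermediate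
11 | (E)-1-[4-(benzyloxy)-2,6-dihydroxy-3,5-dimethoxyphenyl]-3-(diethylamino)-3-(4-methoxyphenyl)prop-2-en-1-one | CCN(CC)/C(=C/C(=O)c1c(O)c(OC)c(OCc2ccccc2)c(OC)c1O)c1ccc(OC)cc1 | intermediate
12 | 7-(benzyloxy)-5-hydroxy-6,8-dimethoxy-2-(4-methoxyphenyl)-4H-chromen-4-one | COc1ccc(-c2cc(=O)c3c(O)c(OC)c(OCc4ccccc4)c(OC)c3o2)cc1 | intermediate
13 | 5,7-bis(benzyloxy)-6,8-dimethoxy-2-(4-methoxyphenyl)-4H-chromen-4-one | COc1ccc(-c2cc(=O)c3c(OCc4ccccc4)c(OC)c(OCc4ccccc4)c(OC)c3o2)cc1 | intermediate
14 | [5,7-bis(benzyloxy)-6,8-dimethoxy-2-(4-methoxyphenyl)-4-oxo-4H-chromen-3-yl]lithium | [Li]c1c(-c2ccc(OC)cc2)oc2c(OC)c(OCc3ccccc3)c(OC)c(OCc3ccccc3)c2c1=O | intermediate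
15 | lithium [5,7-bis(benzyloxy)-6,8-dimethoxy-2-(4-methoxyphenyl)-4-oxo-4H-chromen-3-yl]trimethoxyborate | [Li+].CO[B-](OC)(OC)c1c(-c2ccc(OC)cc2)oc2c(OC)c(OCc3ccccc3)c(OC)c(OCc3ccccc3)c2c1=O | intermediate
16 | 5,7-bis(benzyloxy)-3-hydroxy-6,8-dimethoxy-2-(4-methoxyphenyl)-4H-chromen-4-one | COc1ccc(-c2oc3c(OC)c(OCc4ccccc4)c(OC)c(OCc4ccccc4)c3c(=O)c2O)cc1 | intermediate
17 | 5,7-bis(benzyloxy)-3,6,8-trimethoxy-2-(4-methoxyphenyl)-4H-chromen-4-one | COc1ccc(-c2oc3c(OC)c(OCc4ccccc4)c(OC)c(OCc4ccccc4)c3c(=O)c2OC)cc1 | intermediate
18 | 5,7-dihydroxy-3,6,8-trimethoxy-2-(4-methoxyphenyl)-4H-chromen-4-one | COc1ccc(-c2oc3c(OC)c(O)c(OC)c(O)c3c(=O)c2OC)cc1 | target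

**Step count**
Total: 9 steps. Longest linear sequence: 9 steps (1 to 18); the route is fully linear, with 2, 8 and 9 added as purchased components.

**Steps most likely to fail**

Step 5 (key step). The hindered, electron-rich iodide may add slowly to palladium. Direct coupling without CO insertion, followed by cyclisation to a 2-arylbenzofuran, may compete. The aroylpalladium intermediate may also be intercepted by diethylamine to give an amide. The fallback builds the ynone without palladium or carbon monoxide; it sets out from 7 and comes back to the route at 12. Both hydroxyls of 7 would be protected (MOMCl, i-Pr2NEt, CH2Cl2) to give 5-(benzyloxy)-2-iodo-4,6-dimethoxy-1,3-bis(methoxymethoxy)benzene F1. Iodine–lithium exchange (n-BuLi, THF, −78 °C) should give [4-(benzyloxy)-3,5-dimethoxy-2,6-bis(methoxymethoxy)phenyl]lithium F2. Separately, 9 would be deprotonated (n-BuLi, THF, −78 °C) to lithium (4-methoxyphenyl)acetylide F3 and acylated with N-methoxy-N-methylcarbamoyl chloride to N-methoxy-N-methyl-3-(4-methoxyphenyl)prop-2-ynamide F4. Addition of F2 to F4 at −78 °C should give 1-[4-(benzyloxy)-3,5-dimethoxy-2,6-bis(methoxymethoxy)phenyl]-3-(4-methoxyphenyl)prop-2-yn-1-one F5. HCl in MeOH at 40 °C would remove both methoxymethyl groups to give 10, and Et2NH in EtOH would close it through 11 to 12; any flavone that forms already under the acid is the same compound 12.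

Step 7. Lithiation at C3 may be incomplete, or the base may attack the benzylic positions or open the pyranone ring, and the borate may protonate back to 13 before it is oxidised. The fallback replaces deprotonation by electrophilic oxygen transfer; it sets out from 13 and comes back at 16. Dimethyldioxirane (acetone–CH2Cl2, 0 °C) should epoxidise the C2=C3 bond to racemic 5,7-bis(benzyloxy)-2,3-epoxy-6,8-dimethoxy-2-(4-methoxyphenyl)chroman-4-one F6, in which the cis relation at C2 and C3 is forced by the three-membered ring. A trace of p-TsOH in CH2Cl2 would then open the epoxide and tautomerise it to the flavonol 16.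

Step 3. The second borylation of the hindered, electron-rich dibromide may stall, the ortho-alkoxy boronates may protodeborylate, and the electron-rich resorcinol may be over-oxidised by the basic peroxide. The fallback forms the C–O bonds directly by palladium-catalysed coupling with hydroxide and involves neither boron nor an oxidant; it sets out from 4 and comes back at 6. Pd2(dba)3, tBuXPhos and KOH in 1,4-dioxane–H2O at 100 °C under argon, followed by acidification, should convert both C–Br bonds into C–OH. No new compound is made on the way.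

**Further compounds**
F1 | step 5 | 5-(benzyloxy)-2-iodo-4,6-dimethoxy-1,3-bis(methoxymethoxy)benzene | COCOc1c(I)c(OCOC)c(OC)c(OCc2ccccc2)c1OC
F2 | step 5 | [4-(benzyloxy)-3,5-dimethoxy-2,6-bis(methoxymethoxy)phenyl]lithium | [Li]c1c(OCOC)c(OC)c(OCc2ccccc2)c(OC)c1OCOC
F3 | step 5 | lithium (4-methoxyphenyl)acetylide | [Li]C#Cc1ccc(OC)cc1
F4 | step 5 | N-methoxy-N-methyl-3-(4-methoxyphenyl)prop-2-ynamide | CON(C)C(=O)C#Cc1ccc(OC)cc1
F5 | step 5 | 1-[4-(benzyloxy)-3,5-dimethoxy-2,6-bis(methoxymethoxy)phenyl]-3-(4-methoxyphenyl)prop-2-yn-1-one | COCOc1c(C(=O)C#Cc2ccc(OC)cc2)c(OCOC)c(OC)c(OCc2ccccc2)c1OC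
F6 | step 7 | racemic 5,7-bis(benzyloxy)-2,3-epoxy-6,8-dimethoxy-2-(4-methoxyphenyl)chroman-4-one (one enantiomer drawn) | COc1ccc([C@@]23O[C@@H]2C(=O)c2c(O3)c(OC)c(OCc3ccccc3)c(OC)c2OCc2ccccc2)cc1
F0 | step 3 | none | none
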